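**Plan**
- Retrosynthesis: the two phenols are masked as MOM ethers and the C4 ketone is taken back to a carbinol; ring C is then cut at O1–C8a, the chain at C2–C3 (aldol), and the prenyl group at C8–C1'' (Claisen–Cope relay from the C5 oxygen).
- Enabling feature: O1–C8a is an aryl C(sp2)–O bond of ring A, ortho to C4a which carries the three-carbon chain. The intact C2 carbinol oxygen can therefore be joined to C8a (activated as its triflate), and the C2–O bond is never broken.
- Forward order: rings A and B are purchased arenes. The prenyl group is relayed onto C8, the C2–C3 bond joins the two aryl units, and ring C, the only ring formed, closes last at O1–C8a.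
- Stereochemistry: C2 (S) comes from a reagent-controlled Ipc-boron aldol and is carried unchanged through the cyclisation. The C4 carbinol (1,3-anti, hydroxyl-directed reduction) is temporary and is erased by oxidation.

Key step: step 8

Remark: 2',6'-dihydroxy-4'-methoxyacetophenone (1) is taken as a purchasable building block; ring positions are given in flavanone numbering (C2, C4, C4a, C5–C8, C8a) throughout.

**Route**

Step 1
Reactants: 1 1-(2,6-dihydroxy-4-methoxyphenyl)ethanone; 2 prenyl bromide
Product: 3 1-[2-hydroxy-4-methoxy-6-[(3-methylbut-2-en-1-yl)oxy]phenyl]ethanone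
Conditions: K2CO3, acetone, 50 °C
Reagents that add atoms: none
Why: Williamson O-alkylation should stop at the mono-ether because the remaining hydroxyl of the product is locked in a hydrogen bond to the acetyl carbonyl, and carbonate in acetone favours O- over C-alkylation.

Step 2
Reactants: 3 1-[2-hydroxy-4-methoxy-6-[(3-methylbut-2-en-1-yl)oxy]phenyl]ethanone; 4 trifluoromethanesulfonic anhydride
Product: 5 2-acetyl-5-methoxy-3-[(3-methylbut-2-en-1-yl)oxy]phenyl trifluoromethanesulfonate
Conditions: pyridine, CH2Cl2, 0 °C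
Reagents that add atoms: none
Why: O-sulfonylation of a chelated ortho-acyl phenol with triflic anhydride and pyridine is routine, and at 0 °C neither the prenyl ether nor the methyl ketone should react.

Step 3
Reactants: 5 2-acetyl-5-methoxy-3-[(3-methylbut-2-en-1-yl)oxy]phenyl trifluoromethanesulfonate
Product: 8 2-acetyl-3-hydroxy-5-methoxy-6-(3-methylbut-2-en-1-yl)phenyl trifluoromethanesulfonate, via Claisen ortho-dienone 6 (not isolated), via Cope para-dienone 7 (not isolated)
Conditions: PhNEt2, 200 °C
Reagents that add atoms: none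
Why: An aromatic Claisen rearrangement puts a 1,1-dimethylallyl group on the free ortho carbon (dienone 6) and a Cope shift relays it as a normal prenyl group to the carbon para to the original ether oxygen and ortho to the triflate (dienone 7) before enolisation, which is the known Claisen–Cope course of prenyl ethers of phloroglucinol-type arenes and places the prenyl group at the future C8 without any need to tell two phenols apart.

Step 4
Reactants: 8 2-acetyl-3-hydroxy-5-methoxy-6-(3-methylbut-2-en-1-yl)phenyl trifluoromethanesulfonate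
Product: 9 2-acetyl-5-methoxy-3-(methoxymethoxy)-6-(3-methylbut-2-en-1-yl)phenyl trifluoromethanesulfonate
Conditions: MOMCl, i-Pr2NEt, CH2Cl2, 0 °C → rt
Reagents that add atoms: chloromethyl methyl ether (MOMCl), COCCl
Why: Alkylation of the single phenol with MOMCl under a hindered amine base is standard acetal protection, and the aryl triflate tolerates these non-nucleophilic conditions.

Step 5
Reactants: 10 4-hydroxybenzaldehyde
Product: 11 4-(methoxymethoxy)benzaldehyde
Conditions: MOMCl, i-Pr2NEt, CH2Cl2, 0 °C → rt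
Reagents that add atoms: chloromethyl methyl ether (MOMCl), COCCl
Why: MOM protection of an unhindered, acidic phenol is standard and leaves the aldehyde untouched.

Step 6
Reactants: 9 2-acetyl-5-methoxy-3-(methoxymethoxy)-6-(3-methylbut-2-en-1-yl)phenyl trifluoromethanesulfonate; 11 4-(methoxymethoxy)benzaldehyde
Product: 14 (3S)-3-hydroxy-3-[4-(methoxymethoxy)phenyl]-1-[4-methoxy-6-(methoxymethoxy)-3-(3-methylbut-2-en-1-yl)-2-(trifluoromethanesulfonyloxy)phenyl]propan-1-one, via enol diisopinocampheylborinate 12 (not isolated), via boron aldolate 13 (not isolated)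
Conditions: (+)-Ipc2BCl [from (−)-α-pinene], Et3N, Et2O, 0 °C; then 11, −78 → −20 °C; H2O2, pH 7 buffer, MeOH, 0 °C
Reagents that add atoms: none
Why: In this Ipc-boron aldol (Paterson aldol) the chloroborane and Et3N enolise the methyl group to enol borinate 12, whose reagent-controlled addition to the si face of aldehyde 11 (methyl ketone enol borinates of the (+)-reagent are expected to attack this face) sets the (S)-carbinol that becomes C2, and buffered peroxide work-up frees the aldol without retro-aldol or dehydration.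

Step 7
Reactants: 14 (3S)-3-hydroxy-3-[4-(methoxymethoxy)phenyl]-1-[4-methoxy-6-(methoxymethoxy)-3-(3-methylbut-2-en-1-yl)-2-(trifluoromethanesulfonyloxy)phenyl]propan-1-one
Product: 15 (1S,3S)-1-[4-(methoxymethoxy)phenyl]-3-[4-methoxy-6-(methoxymethoxy)-3-(3-methylbut-2-en-1-yl)-2-(trifluoromethanesulfonyloxy)phenyl]propane-1,3-diol
Conditions: Me4NBH(OAc)3, MeCN–AcOH, −30 °C
Reagents that add atoms: none
Why: In this Evans–Saksena reduction the β-hydroxyl exchanges onto triacetoxyborohydride and delivers hydride intramolecularly through a chair-like transition state, which should give the 1,3-anti diol and hence the (S) configuration at the new carbinol, while the MOM ethers, triflate and prenyl group are inert at −30 °C.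

Step 8
Reactants: 15 (1S,3S)-1-[4-(methoxymethoxy)phenyl]-3-[4-methoxy-6-(methoxymethoxy)-3-(3-methylbut-2-en-1-yl)-2-(trifluoromethanesulfonyloxy)phenyl]propane-1,3-diol
Product: 16 (2S,4S)-7-methoxy-5-(methoxymethoxy)-2-[4-(methoxymethoxy)phenyl]-8-(3-methylbut-2-en-1-yl)-3,4-dihydro-2H-chromen-4-ol
Conditions: RockPhos Pd G3 (5 mol%), Cs2CO3, toluene, 80 °C
Reagents that add atoms: none
Why: Palladium(0) carrying the bulky biaryl di-tert-butylphosphine inserts into the C8a–OTf bond, carbonate-assisted exchange of triflate for the C2 alkoxide gives a seven-membered aryl–palladium–alkoxide, and C–O reductive elimination forms the O1–C8a bond. The closest known reaction type is the Buchwald–Hartwig-type intramolecular etherification of secondary alcohols with aryl halides or sulfonates to chromans, which leaves the carbinol configuration untouched. Ring C closes as a six-membered ring by reductive elimination at the arene carbon, so the C2–O bond is never broken. No stereocentre is created: C2 (S) from the aldol and C4 (S) from the anti reduction are spectators. The step needs the C2 over the C4 hydroxyl, which ring size secures (the C4 alkoxide could only close a four-membered ring and, held in a five-membered chelate, cannot align its C–H bond with palladium), and it needs C–O reductive elimination over β-hydride elimination at the C2 alkoxide, which the bulky ligand is chosen to enforce. The ortho prenyl alkene should not intercept the arylpalladium, since only a 4-exo or 5-endo insertion into a trisubstituted alkene would be open to it.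

Step 9
Reactants: 16 (2S,4S)-7-methoxy-5-(methoxymethoxy)-2-[4-(methoxymethoxy)phenyl]-8-(3-methylbut-2-en-1-yl)-3,4-dihydro-2H-chromen-4-ol
Product: 17 (2S)-7-methoxy-5-(methoxymethoxy)-2-[4-(methoxymethoxy)phenyl]-8-(3-methylbut-2-en-1-yl)-2,3-dihydro-4H-chromen-4-one
Conditions: TPAP (5 mol%), NMO, 4 Å MS, CH2Cl2, rt
Reagents that add atoms: none
Why: Ley–Griffith oxidation converts the secondary benzylic carbinol into the C4 ketone under neutral conditions, deleting the temporary C4 stereocentre while the C2 centre, the prenyl alkene and the MOM ethers are untouched.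

Step 10
Reactants: 17 (2S)-7-methoxy-5-(methoxymethoxy)-2-[4-(methoxymethoxy)phenyl]-8-(3-methylbut-2-en-1-yl)-2,3-dihydro-4H-chromen-4-one
Product: 18 Mundulea flavanone B, (2S)-5-hydroxy-2-(4-hydroxyphenyl)-7-methoxy-8-(3-methylbut-2-en-1-yl)-2,3-dihydro-4H-chromen-4-one
Conditions: HCl (1.25 M in MeOH), rt
Reagents that add atoms: none
Why: Acid-catalysed acetal exchange with methanol removes both MOM groups, and because C8 is flanked by the 7-methoxy group and the ring oxygen no free phenol can add to the prenyl alkene, while the flavanone C2 centre should be configurationally stable in mild acid.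

**Compound list**

1 | 1-(2,6-dihydroxy-4-methoxyphenyl)ethanone (2',6'-dihydroxy-4'-methoxyacetophenone) | CC(=O)c1c(O)cc(OC)cc1O | starting material
2 | prenyl bromide (1-bromo-3-methylbut-2-ene) | CC(C)=CCBr | starting material
3 | 1-[2-hydroxy-4-methoxy-6-[(3-methylbut-2-en-1-yl)oxy]phenyl]ethanone | CC(=O)c1c(O)cc(OC)cc1OCC=C(C)C | intermediate
4 | trifluoromethanesulfonic anhydride | O=S(=O)(OS(=O)(=O)C(F)(F)F)C(F)(F)F | starting material
5 | 2-acetyl-5-methoxy-3-[(3-methylbut-2-en-1-yl)oxy]phenyl trifluoromethanesulfonate | CC(=O)c1c(OCC=C(C)C)cc(OC)cc1OS(=O)(=O)C(F)(F)F | intermediate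
6 | Claisen ortho-dienone, 2-acetyl-5-methoxy-4-(2-methylbut-3-en-2-yl)-3-oxocyclohexa-1,5-dien-1-yl trifluoromethanesulfonate (racemic, formed in situ) | CC(=O)C1=C(OS(=O)(=O)C(F)(F)F)C=C(OC)C(C(C)(C)C=C)C1=O | intermediate
7 | Cope para-dienone, 2-acetyl-5-methoxy-6-(3-methylbut-2-en-1-yl)-3-oxocyclohexa-1,4-dien-1-yl trifluoromethanesulfonate (racemic, formed in situ) | CC(=O)C1=C(OS(=O)(=O)C(F)(F)F)C(CC=C(C)C)C(OC)=CC1=O | intermediate
8 | 2-acetyl-3-hydroxy-5-methoxy-6-(3-methylbut-2-en-1-yl)phenyl trifluoromethanesulfonate | CC(=O)c1c(O)cc(OC)c(CC=C(C)C)c1OS(=O)(=O)C(F)(F)F | intermediate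
9 | 2-acetyl-5-methoxy-3-(methoxymethoxy)-6-(3-methylbut-2-en-1-yl)phenyl trifluoromethanesulfonate | CC(=O)c1c(OCOC)cc(OC)c(CC=C(C)C)c1OS(=O)(=O)C(F)(F)F | intermediate
10 | 4-hydroxybenzaldehyde | O=Cc1ccc(O)cc1 | starting material
11 | 4-(methoxymethoxy)benzaldehyde | COCOc1ccc(C=O)cc1 | intermediate
12 | enol diisopinocampheylborinate of ketone 9, Ipc groups from (−)-α-pinene (formed in situ) | C=C(OB([C@H]1C[C@H]2C[C@@H]([C@@H]1C)C2(C)C)[C@H]1C[C@H]2C[C@@H]([C@@H]1C)C2(C)C)c1c(OCOC)cc(OC)c(CC=C(C)C)c1OS(=O)(=O)C(F)(F)F | intermediate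
13 | boron aldolate, O-diisopinocampheylboryl derivative of aldol 14 (formed in situ) | CC(C)=CCc1c(OC)cc(OCOC)c(C(=O)C[C@H](OB([C@H]2C[C@H]3C[C@@H]([C@@H]2C)C3(C)C)[C@H]2C[C@H]3C[C@@H]([C@@H]2C)C3(C)C)c2ccc(OCOC)cc2)c1OS(=O)(=O)C(F)(F)F | intermediate
14 | (3S)-3-hydroxy-3-[4-(methoxymethoxy)phenyl]-1-[4-methoxy-6-(methoxymethoxy)-3-(3-methylbut-2-en-1-yl)-2-(trifluoromethanesulfonyloxy)phenyl]propan-1-one | CC(C)=CCc1c(OC)cc(OCOC)c(C(=O)C[C@H](O)c2ccc(OCOC)cc2)c1OS(=O)(=O)C(F)(F)F | intermediate
15 | (1S,3S)-1-[4-(methoxymethoxy)phenyl]-3-[4-methoxy-6-(methoxymethoxy)-3-(3-methylbut-2-en-1-yl)-2-(trifluoromethanesulfonyloxy)phenyl]propane-1,3-diol | O[C@H](c1ccc(OCOC)cc1)C[C@H](O)c1c(OCOC)cc(OC)c(CC=C(C)C)c1OS(=O)(=O)C(F)(F)F | intermediate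
16 | (2S,4S)-7-methoxy-5-(methoxymethoxy)-2-[4-(methoxymethoxy)phenyl]-8-(3-methylbut-2-en-1-yl)-3,4-dihydro-2H-chromen-4-ol | COc1cc(OCOC)c2c(c1CC=C(C)C)O[C@H](c1ccc(OCOC)cc1)C[C@@H]2O | intermediate
17 | (2S)-7-methoxy-5-(methoxymethoxy)-2-[4-(methoxymethoxy)phenyl]-8-(3-methylbut-2-en-1-yl)-2,3-dihydro-4H-chromen-4-one | COc1cc(OCOC)c2c(c1CC=C(C)C)O[C@H](c1ccc(OCOC)cc1)CC2=O | intermediate
18 | Mundulea flavanone B, (2S)-5-hydroxy-2-(4-hydroxyphenyl)-7-methoxy-8-(3-methylbut-2-en-1-yl)-2,3-dihydro-4H-chromen-4-one | COc1cc(O)c2c(c1CC=C(C)C)O[C@H](c1ccc(O)cc1)CC2=O | target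

**Step count**

Total steps: 10. Longest linear sequence: 9 (steps 1–4 and 6–10, from 1); step 5 is a one-step side branch.

**Steps most likely to fail, with fallbacks**

1. Step 8 (palladium etherification).
   - What may go wrong: β-hydride elimination from a palladium alkoxide could oxidise a carbinol and reduce the arene, or erode C2 through reversible ketone insertion. Base-induced loss of the triflyl group, or its migration to the neighbouring C4 alkoxide, could also outrun oxidative addition of the hindered triflate.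
   - Fallback: ring C is closed from the phenol side with inversion at C2. Setting out from ketone 9 (with aldehyde 11), the aldol of step 6 is run with (−)-Ipc2BCl to give (3R)-3-hydroxy-3-[4-(methoxymethoxy)phenyl]-1-[4-methoxy-6-(methoxymethoxy)-3-(3-methylbut-2-en-1-yl)-2-(trifluoromethanesulfonyloxy)phenyl]propan-1-one F1. Reduction as in step 7 gives (1R,3R)-1-[4-(methoxymethoxy)phenyl]-3-[4-methoxy-6-(methoxymethoxy)-3-(3-methylbut-2-en-1-yl)-2-(trifluoromethanesulfonyloxy)phenyl]propane-1,3-diol F2. Et4NOH in dioxane removes the triflyl group to give (1R,3R)-1-[4-(methoxymethoxy)phenyl]-3-[2-hydroxy-4-methoxy-6-(methoxymethoxy)-3-(3-methylbut-2-en-1-yl)phenyl]propane-1,3-diol F3. Mitsunobu cyclisation (PPh3, DIAD, THF, 0 °C) lets the C8a phenol displace the activated C2 carbinol with inversion, giving (2S,4R)-7-methoxy-5-(methoxymethoxy)-2-[4-(methoxymethoxy)phenyl]-8-(3-methylbut-2-en-1-yl)-3,4-dihydro-2H-chromen-4-ol F4. Oxidation as in step 9 then comes back to the route at flavanone 17.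

2. Step 6 (Ipc-boron aldol).
   - What may go wrong: facial discrimination by the Ipc ligands may be incomplete, since methyl ketone enol borinates are only moderately selective, and enolisation of the doubly ortho-substituted ketone may be sluggish.
   - Fallback: C2 is set by catalytic reduction instead of by the aldol. Setting out from ketone 9 and aldehyde 11, a lithium aldol (LDA, THF, −78 °C) gives racemic 3-hydroxy-3-[4-(methoxymethoxy)phenyl]-1-[4-methoxy-6-(methoxymethoxy)-3-(3-methylbut-2-en-1-yl)-2-(trifluoromethanesulfonyloxy)phenyl]propan-1-one F5. Dess–Martin oxidation gives 1-[4-(methoxymethoxy)phenyl]-3-[4-methoxy-6-(methoxymethoxy)-3-(3-methylbut-2-en-1-yl)-2-(trifluoromethanesulfonyloxy)phenyl]propane-1,3-dione F6. Noyori asymmetric transfer hydrogenation (RuCl[(S,S)-TsDPEN](p-cymene), HCO2H–Et3N) should reduce only the unhindered 4-(methoxymethoxy)benzoyl carbonyl, the other being shielded by two ortho substituents, and comes back to the route at aldol 14.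

3. Step 3 (Claisen–Cope relay).
   - What may go wrong: dienone 6 may enolise before the Cope shift, leaving a 1,1-dimethylallyl group on the carbon that becomes C6, or the triflyl group may be lost at 200 °C.
   - Fallback: direct C-prenylation, with the two phenols then told apart by their steric environment. Setting out from 1, prenyl bromide 2 with DBU in THF gives 1-[2,6-dihydroxy-4-methoxy-3-(3-methylbut-2-en-1-yl)phenyl]ethanone F7. MOMCl and i-Pr2NEt should protect the hydroxyl that is not flanked by the prenyl group, giving 1-[2-hydroxy-4-methoxy-6-(methoxymethoxy)-3-(3-methylbut-2-en-1-yl)phenyl]ethanone F8. Triflation of the remaining phenol with anhydride 4 and pyridine comes back to the route at ketone 9.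

**Further compounds**

F1 | step 8 | (3R)-3-hydroxy-3-[4-(methoxymethoxy)phenyl]-1-[4-methoxy-6-(methoxymethoxy)-3-(3-methylbut-2-en-1-yl)-2-(trifluoromethanesulfonyloxy)phenyl]propan-1-one | CC(C)=CCc1c(OC)cc(OCOC)c(C(=O)C[C@@H](O)c2ccc(OCOC)cc2)c1OS(=O)(=O)C(F)(F)F
F2 | step 8 | (1R,3R)-1-[4-(methoxymethoxy)phenyl]-3-[4-methoxy-6-(methoxymethoxy)-3-(3-methylbut-2-en-1-yl)-2-(trifluoromethanesulfonyloxy)phenyl]propane-1,3-diol | O[C@@H](c1ccc(OCOC)cc1)C[C@@H](O)c1c(OCOC)cc(OC)c(CC=C(C)C)c1OS(=O)(=O)C(F)(F)F
F3 | step 8 | (1R,3R)-1-[4-(methoxymethoxy)phenyl]-3-[2-hydroxy-4-methoxy-6-(methoxymethoxy)-3-(3-methylbut-2-en-1-yl)phenyl]propane-1,3-diol | O[C@@H](c1ccc(OCOC)cc1)C[C@@H](O)c1c(OCOC)cc(OC)c(CC=C(C)C)c1O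
F4 | step 8 | (2S,4R)-7-methoxy-5-(methoxymethoxy)-2-[4-(methoxymethoxy)phenyl]-8-(3-methylbut-2-en-1-yl)-3,4-dihydro-2H-chromen-4-ol | COc1cc(OCOC)c2c(c1CC=C(C)C)O[C@H](c1ccc(OCOC)cc1)C[C@H]2O
F5 | step 6 | racemic 3-hydroxy-3-[4-(methoxymethoxy)phenyl]-1-[4-methoxy-6-(methoxymethoxy)-3-(3-methylbut-2-en-1-yl)-2-(trifluoromethanesulfonyloxy)phenyl]propan-1-one | CC(C)=CCc1c(OC)cc(OCOC)c(C(=O)CC(O)c2ccc(OCOC)cc2)c1OS(=O)(=O)C(F)(F)F
F6 | step 6 | 1-[4-(methoxymethoxy)phenyl]-3-[4-methoxy-6-(methoxymethoxy)-3-(3-methylbut-2-en-1-yl)-2-(trifluoromethanesulfonyloxy)phenyl]propane-1,3-dione | CC(C)=CCc1c(OC)cc(OCOC)c(C(=O)CC(=O)c2ccc(OCOC)cc2)c1OS(=O)(=O)C(F)(F)F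
F7 | step 3 | 1-[2,6-dihydroxy-4-methoxy-3-(3-methylbut-2-en-1-yl)phenyl]ethanone | CC(=O)c1c(O)cc(OC)c(CC=C(C)C)c1O
F8 | step 3 | 1-[2-hydroxy-4-methoxy-6-(methoxymethoxy)-3-(3-methylbut-2-en-1-yl)phenyl]ethanone | CC(=O)c1c(OCOC)cc(OC)c(CC=C(C)C)c1O
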